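The route rests on cutting the bond between ring A and the two-carbon bridge from ring D. That bridge enters ring A at C4, para to the oxygen-bearing C1 and meta to the diaryl ether carbon C2. This is the site to which an O-methyl donor sends an electrophile. An acylium ion raised on the ring D side chain therefore attacks the unfunctionalised C4–H of a guaiacol-derived ring A, forming one C–C bond and the 18-membered ring in one operation. The precursor is the open four-ring chain ending in a ring D acetic acid, with ring A as methyl ether and the ring C catechol deactivated as diacetate.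

Key step: step 10

Remark: ring A = monohydroxy ring (C1 bears OMe/OH, C2 bears the oxygen to ring B, C4 is para to C1), ring B = para-phenylene, ring C = catechol ring, ring D = meta-phenylene; stilbenes 9 and 12 are carried as E/Z mixtures because step 8 saturates the double bond, and the target has no stereocentre.

Step 1
Reactants: 1 guaiacol; 2 4-fluorobenzaldehyde
Product: 3 4-(2-methoxyphenoxy)benzaldehyde
Conditions: K2CO3, DMF, 120 °C
Reagents that add atoms: none
Why: Nucleophilic aromatic substitution, in which the para-formyl group stabilises the Meisenheimer adduct and fluoride is the best leaving group for this mechanism, so the A–O–B diaryl ether should form without any metal.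

Step 2
Reactants: 3 4-(2-methoxyphenoxy)benzaldehyde
Product: 4 [4-(2-methoxyphenoxy)phenyl]methanol
Conditions: NaBH4, MeOH, 0 °C
Reagents that add atoms: none
Why: Hydride reduction of an aromatic aldehyde with NaBH4 is chemoselective and leaves both aryl ethers untouched.

Step 3
Reactants: 4 [4-(2-methoxyphenoxy)phenyl]methanol
Product: 5 [4-(2-methoxyphenoxy)benzyl]triphenylphosphonium bromide
Conditions: PPh3·HBr, MeCN, reflux
Reagents that add atoms: triphenylphosphine hydrobromide, Br.c1ccc(cc1)P(c1ccccc1)c1ccccc1
Why: Direct phosphonium salt formation from a benzylic alcohol, in which HBr ionises the para-aryloxy-stabilised benzylic position and PPh3 captures it, saving a separate bromination and leaving the aryl methyl ether intact at this acidity.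

Step 4
Reactants: 6 2,3,4-trihydroxybenzaldehyde
Product: 7 3,4-bis(benzyloxy)-2-hydroxybenzaldehyde
Conditions: NaH (3.2 equiv), degassed DMF, 0 °C; BnBr (2.0 equiv), 0 °C to rt; aq. HCl
Reagents that add atoms: benzyl bromide, BrCc1ccccc1
Why: Williamson etherification after full deprotonation, in which the 3-oxide (not conjugated with the formyl group) and the unhindered 4-oxide are the two most nucleophilic sites while the 2-oxide is a sodium-chelated vinylogous carboxylate flanked on both sides, so two equivalents of benzyl bromide should stop at the 3,4-diether.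

Step 5
Reactants: 5 [4-(2-methoxyphenoxy)benzyl]triphenylphosphonium bromide; 7 3,4-bis(benzyloxy)-2-hydroxybenzaldehyde
Product: 9 2,3-bis(benzyloxy)-6-{2-[4-(2-methoxyphenoxy)phenyl]ethenyl}phenol (E/Z mixture), via phosphonium ylide 8 (not isolated)
Conditions: 5 (1.2 equiv), KOtBu (2.4 equiv), THF, 0 °C; then 7, rt to 45 °C; aq. HCl
Reagents that add atoms: none
Why: Wittig olefination, in which one equivalent of base parks the phenol as phenoxide and the other makes the semi-stabilised ylide 8 that still adds to the deactivated aldehyde; consuming the formyl group now means that no salicylaldehyde later meets an arylacetic ester under base, a pairing that condenses to 3-arylcoumarins.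

Step 6
Reactants: 10 3-iodophenylacetic acid
Product: 11 benzyl (3-iodophenyl)acetate
Conditions: BnBr, K2CO3, DMF, rt
Reagents that add atoms: benzyl bromide, BrCc1ccccc1
Why: SN2 O-alkylation of the carboxylate; the benzyl ester is chosen because it falls in the same hydrogenolysis as the ring C benzyl ethers, so no ester ever has to be hydrolysed once base-labile aryl acetates are in place.

Step 7
Reactants: 9 2,3-bis(benzyloxy)-6-{2-[4-(2-methoxyphenoxy)phenyl]ethenyl}phenol; 11 benzyl (3-iodophenyl)acetate
Product: 12 benzyl [3-(2,3-bis(benzyloxy)-6-{2-[4-(2-methoxyphenoxy)phenyl]ethenyl}phenoxy)phenyl]acetate (E/Z mixture)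
Conditions: 11 (1.5 equiv), CuI (10 mol %), picolinic acid (20 mol %), K3PO4, DMSO, 4 Å MS, 90 °C, argon
Reagents that add atoms: none
Why: Ullmann-type copper-catalysed C–O coupling in the picolinic acid/DMSO variant suited to phenols with two ortho substituents, helped by a phenol that is electron-rich now that the formyl group is gone and by an unhindered aryl iodide that can be used in excess.

Step 8
Reactants: 12 benzyl [3-(2,3-bis(benzyloxy)-6-{2-[4-(2-methoxyphenoxy)phenyl]ethenyl}phenoxy)phenyl]acetate
Product: 13 [3-(2,3-dihydroxy-6-{2-[4-(2-methoxyphenoxy)phenyl]ethyl}phenoxy)phenyl]acetic acid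
Conditions: H2 (1 atm), Pd/C, EtOAc–EtOH, rt
Reagents that add atoms: none
Why: Catalytic hydrogenation and hydrogenolysis over Pd/C should saturate the stilbene and cleave both benzyl ethers and the benzyl ester in one neutral operation, while diaryl ethers and the aryl methyl ether are inert.

Step 9
Reactants: 13 [3-(2,3-dihydroxy-6-{2-[4-(2-methoxyphenoxy)phenyl]ethyl}phenoxy)phenyl]acetic acid
Product: 15 [3-(2,3-diacetoxy-6-{2-[4-(2-methoxyphenoxy)phenyl]ethyl}phenoxy)phenyl]acetic acid (open precursor), via mixed anhydride 14 (not isolated)
Conditions: Ac2O, pyridine, 0 °C to rt, argon; then H2O, rt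
Reagents that add atoms: acetic anhydride, CC(=O)OC(C)=O
Why: Pyridine-promoted O-acetylation of both phenols, during which the carboxyl group is only transiently tied up as mixed anhydride 14 that the water quench hydrolyses, and leaving out DMAP and heat avoids Dakin–West-type chemistry of the arylacetic acid.

Step 10
Reactants: 15 [3-(2,3-diacetoxy-6-{2-[4-(2-methoxyphenoxy)phenyl]ethyl}phenoxy)phenyl]acetic acid
Product: 17 macrocyclic aryl ketone (ring A methyl ether; ring C diacetate; C=O on the bridge carbon bonded to ring A), via acid chloride 16 (not isolated)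
Conditions: (COCl)2, cat. DMF, CH2Cl2, 0 °C to rt, evaporate; then syringe-pump addition (12 h) into SnCl4 (5 equiv), CH2Cl2, 0 °C to rt, final ca. 1 mM
Reagents that add atoms: none
Why: SnCl4 ionises acid chloride 16 to the arylacetyl cation, which adds to C4 of ring A, and loss of the C4 proton from the Wheland intermediate restores the arene and leaves ketone 17 bound to tin until work-up. The closest known reaction type is the high-dilution intramolecular Friedel–Crafts acylation by which ω-arylalkanoyl chlorides are closed to macrocyclic aryl ketones. The one ring formed is the 18-membered macrocycle, closed by intramolecular electrophilic aromatic substitution in which the terminal acyl carbon of the ring D chain bonds to ring A, so that ring A ends up bridged through C2 and C4; no stereocentre arises. The step needs site selectivity among four arenes: ring C is switched off by its two acetoxy groups and is out of reach anyway, ring D cannot reach its own side chain, and ring B offers only carbons ortho to a weaker aryloxy donor or to an alkyl group, where acylation under a Lewis acid as mild as SnCl4 is slow and would have to build a strained 12- or 13-membered cyclophane. Within ring A the methoxy oxygen, whose lone pair is not shared with a second arene, is a stronger para director than the aryloxy oxygen, which disfavours C5, while attack at C6 would push the methoxy group into the ring cavity and C3 lacks methoxy activation. Ring closure is favoured over chain growth by slow addition of 16 into excess SnCl4 at about 1 mM, the excess also saturating the acetate carbonyl groups.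

Step 11
Reactants: 17 macrocyclic aryl ketone
Product: 18 marchantin H ring A methyl ether ring C diacetate
Conditions: Et3SiH, CF3CO2H, CH2Cl2, rt
Reagents that add atoms: none
Why: Ionic hydrogenation, in which the protonated para-methoxyaryl ketone takes hydride from Et3SiH, the benzylic alcohol ionises to a methoxy-stabilised cation that takes a second hydride, and aryl acetates and aryl ethers are stable in CF3CO2H.

Step 12
Reactants: 18 marchantin H ring A methyl ether ring C diacetate
Product: 20 marchantin H, via aryloxydibromoborane 19 (not isolated)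
Conditions: BBr3 (6 equiv), CH2Cl2, −78 °C to rt; then MeOH, 40 °C, evaporate
Reagents that add atoms: none
Why: Lewis-acid aryl methyl ether cleavage followed by acid-catalysed transesterification, since BBr3 dealkylates only the O–CH3 bond (diaryl ethers offer no sp3 carbon) and the HBr released when methanol destroys the boron species methanolyses both aryl acetates, so the air-sensitive catechol is unveiled under acidic and not basic conditions.

Compound list
1 | guaiacol | COc1ccccc1O | starting material
2 | 4-fluorobenzaldehyde | O=Cc1ccc(F)cc1 | starting material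
3 | 4-(2-methoxyphenoxy)benzaldehyde | COc1ccccc1Oc1ccc(C=O)cc1 | intermediate
4 | [4-(2-methoxyphenoxy)phenyl]methanol | COc1ccccc1Oc1ccc(CO)cc1 | intermediate
5 | [4-(2-methoxyphenoxy)benzyl]triphenylphosphonium bromide | COc1ccccc1Oc1ccc(C[P+](c2ccccc2)(c2ccccc2)c2ccccc2)cc1.[Br-] | intermediate
6 | 2,3,4-trihydroxybenzaldehyde | O=Cc1ccc(O)c(O)c1O | starting material
7 | 3,4-bis(benzyloxy)-2-hydroxybenzaldehyde | O=Cc1ccc(OCc2ccccc2)c(OCc2ccccc2)c1O | intermediate
8 | [4-(2-methoxyphenoxy)benzylidene]triphenylphosphorane (ylide, not isolated) | COc1ccccc1Oc1ccc(C=P(c2ccccc2)(c2ccccc2)c2ccccc2)cc1 | intermediate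
9 | 2,3-bis(benzyloxy)-6-{2-[4-(2-methoxyphenoxy)phenyl]ethenyl}phenol (E/Z mixture, geometry left open) | COc1ccccc1Oc1ccc(C=Cc2ccc(OCc3ccccc3)c(OCc3ccccc3)c2O)cc1 | intermediate
10 | 3-iodophenylacetic acid | OC(=O)Cc1cccc(I)c1 | starting material
11 | benzyl (3-iodophenyl)acetate | O=C(Cc1cccc(I)c1)OCc1ccccc1 | intermediate
12 | benzyl [3-(2,3-bis(benzyloxy)-6-{2-[4-(2-methoxyphenoxy)phenyl]ethenyl}phenoxy)phenyl]acetate (E/Z mixture, geometry left open) | COc1ccccc1Oc1ccc(C=Cc2ccc(OCc3ccccc3)c(OCc3ccccc3)c2Oc2cccc(CC(=O)OCc3ccccc3)c2)cc1 | intermediate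
13 | [3-(2,3-dihydroxy-6-{2-[4-(2-methoxyphenoxy)phenyl]ethyl}phenoxy)phenyl]acetic acid | COc1ccccc1Oc1ccc(CCc2ccc(O)c(O)c2Oc2cccc(CC(O)=O)c2)cc1 | intermediate
14 | acetic [3-(2,3-diacetoxy-6-{2-[4-(2-methoxyphenoxy)phenyl]ethyl}phenoxy)phenyl]acetic anhydride (not isolated) | COc1ccccc1Oc1ccc(CCc2ccc(OC(C)=O)c(OC(C)=O)c2Oc2cccc(CC(=O)OC(C)=O)c2)cc1 | intermediate
15 | [3-(2,3-diacetoxy-6-{2-[4-(2-methoxyphenoxy)phenyl]ethyl}phenoxy)phenyl]acetic acid (key-step precursor) | COc1ccccc1Oc1ccc(CCc2ccc(OC(C)=O)c(OC(C)=O)c2Oc2cccc(CC(O)=O)c2)cc1 | intermediate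
16 | [3-(2,3-diacetoxy-6-{2-[4-(2-methoxyphenoxy)phenyl]ethyl}phenoxy)phenyl]acetyl chloride (not isolated) | COc1ccccc1Oc1ccc(CCc2ccc(OC(C)=O)c(OC(C)=O)c2Oc2cccc(CC(Cl)=O)c2)cc1 | intermediate
17 | macrocyclic aryl ketone, ring A methyl ether, ring C diacetate (key-step product) | COc1ccc2cc1Oc1ccc(cc1)CCc1ccc(OC(C)=O)c(OC(C)=O)c1Oc1cccc(c1)CC2=O | intermediate
18 | marchantin H ring A methyl ether ring C diacetate | COc1ccc2cc1Oc1ccc(cc1)CCc1ccc(OC(C)=O)c(OC(C)=O)c1Oc1cccc(c1)CC2 | intermediate
19 | ring A aryloxydibromoborane of the ring C diacetate (not isolated) | BrB(Br)Oc1ccc2cc1Oc1ccc(cc1)CCc1ccc(OC(C)=O)c(OC(C)=O)c1Oc1cccc(c1)CC2 | intermediate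
20 | marchantin H | Oc1ccc2cc1Oc1ccc(cc1)CCc1ccc(O)c(O)c1Oc1cccc(c1)CC2 | target

Total step count: 12
Longest linear sequence: 10 (steps 1, 2, 3, 5, 7, 8, 9, 10, 11, 12)

Steps most likely to fail

Step 10. Chain growth by intermolecular acylation may outrun ring closure. The acylium ion may also attack C5 instead of C4, or lose CO before it finds ring A.
- The fallback sets out from 15 and comes back at 18.
- Acid 15 would be iodinated with N-iodosuccinimide and catalytic CF3CO2H in MeCN. This follows the same para-to-methoxy preference but lets the regiochemistry be secured and purified on an open-chain compound, giving the ring A C4 iodo acid F1.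
- BH3·THF at 0 °C would reduce the carboxyl group in the presence of the aryl acetates to the primary alcohol F2, and Dess–Martin periodinane would give the arylacetaldehyde F3.
- A Nozaki–Hiyama–Kishi ring closure (CrCl2, catalytic NiCl2, DMF, slow addition) would then form the same ring A–carbon bond from an arylchromium species whose position is fixed by the iodine, giving the racemic macrocyclic benzylic alcohol F4.
- The hydroxyl group of F4 would be removed with Et3SiH and CF3CO2H to reach 18.

Step 7. The coupling may stall because the phenoxide is flanked on both sides, while the arylacetic ester slowly enolises and self-condenses under the basic, hot conditions.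
- The fallback sets out from 11 and 9 and comes back at 12.
- Iodide 11 would be oxidised with mCPBA and TsOH·H2O in MeCN, and the trivalent iodine species trapped with 1,3,5-trimethoxybenzene, to give the aryl(2,4,6-trimethoxyphenyl)iodonium tosylate F5.
- Phenol 9 with K2CO3 in toluene at about 50 °C would then be O-arylated without metal by ligand coupling at iodine.
- The electron-rich trimethoxyphenyl group stays on iodine, so only the ring D aryl group is transferred and 12 results. Crowded phenols are good partners in this reaction type.

Step 4. Site selectivity may erode through alkylation at the 2-oxygen or over-alkylation, and the polyphenoxide may be oxidised by traces of air.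
- The fallback sets out from 6 and comes back at 7.
- Exhaustive benzylation (excess BnBr, K2CO3, DMF) asks for no selectivity and would give 2,3,4-tris(benzyloxy)benzaldehyde F6.
- MgBr2·OEt2 in toluene–Et2O at reflux would then remove only the benzyl group ortho to the formyl group. Magnesium chelated between the aldehyde oxygen and the 2-oxygen activates that ether alone toward bromide, giving 7.

Further compounds
F1 | step 10 | [3-(2,3-diacetoxy-6-{2-[4-(5-iodo-2-methoxyphenoxy)phenyl]ethyl}phenoxy)phenyl]acetic acid | COc1ccc(I)cc1Oc1ccc(CCc2ccc(OC(C)=O)c(OC(C)=O)c2Oc2cccc(CC(O)=O)c2)cc1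
F2 | step 10 | 2-[3-(2,3-diacetoxy-6-{2-[4-(5-iodo-2-methoxyphenoxy)phenyl]ethyl}phenoxy)phenyl]ethanol | COc1ccc(I)cc1Oc1ccc(CCc2ccc(OC(C)=O)c(OC(C)=O)c2Oc2cccc(CCO)c2)cc1
F3 | step 10 | [3-(2,3-diacetoxy-6-{2-[4-(5-iodo-2-methoxyphenoxy)phenyl]ethyl}phenoxy)phenyl]acetaldehyde | COc1ccc(I)cc1Oc1ccc(CCc2ccc(OC(C)=O)c(OC(C)=O)c2Oc2cccc(CC=O)c2)cc1
F4 | step 10 | macrocyclic benzylic alcohol, ring A methyl ether, ring C diacetate (racemic) | COc1ccc2cc1Oc1ccc(cc1)CCc1ccc(OC(C)=O)c(OC(C)=O)c1Oc1cccc(c1)CC2O
F5 | step 7 | {3-[2-(benzyloxy)-2-oxoethyl]phenyl}(2,4,6-trimethoxyphenyl)iodonium 4-toluenesulfonate | COc1cc(OC)c([I+]c2cccc(CC(=O)OCc3ccccc3)c2)c(OC)c1.Cc1ccc(cc1)S([O-])(=O)=O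
F6 | step 4 | 2,3,4-tris(benzyloxy)benzaldehyde | O=Cc1ccc(OCc2ccccc2)c(OCc2ccccc2)c1OCc1ccccc1
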